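**Plan**
- Numbering follows the chroman-2-one core: ring A is the benzo ring (C4a–C8a), ring B the lactone (O1, C2, C3, C4, C4a, C8a). The retrosynthesis cuts, in order: three protective O–benzyl bonds (O5 and both catechol oxygens), the Cα=Cβ bond of the C8 enone, C2–O1 and C2–C3 of ring B, and the C4–C4a bond.
- Enabling feature: in ring B the carbonyl carbon C2 only links O1 to the C3 methylene, and C4 carries one hydrogen. Removing C2 as CO therefore leaves an ortho-(1-phenylvinyl)phenol on ring A.
- Forward order: ring A is bought as phloroacetophenone and O5 is benzylated. The carbon that becomes C4a is iodinated and coupled to the 1-phenylvinyl unit, and ring B is closed with CO.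
- The caffeoyl chain is then joined by an acid-promoted aldol condensation that spares the lactone, and the benzyl groups are removed at −78 °C.
- Stereochemistry: C4 (R) is the only stereocentre. It arises in the ring B closure by face-selective addition of a chiral diphosphine palladium hydride to the 1,1-diarylethene. The enone is E by thermodynamic control of the dehydration.

Key step: step 4

Assumption: the ligand is defined as the enantiomer of WingPhos that delivers hydrogen to the face of 5 that leads to 4R; a first run shows which one this is.

Step 1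
Reactants: 1 2',4',6'-trihydroxyacetophenone
Product: 2 1-[4-(benzyloxy)-2,6-dihydroxyphenyl]ethanone
Conditions: BnBr (1.0 equiv), K2CO3 (1.0 equiv), acetone, reflux
Reagents that add atoms: benzyl bromide, BrCc1ccccc1
Why: Williamson ether synthesis in which the 4-OH, the only hydroxyl not hydrogen-bonded to the acetyl carbonyl and the most acidic one, is alkylated first, so one equivalent of halide and base should favour the 4-monoether and any dibenzyl ether is removed by chromatography.

Step 2
Reactants: 2 1-[4-(benzyloxy)-2,6-dihydroxyphenyl]ethanone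
Product: 3 1-[4-(benzyloxy)-2,6-dihydroxy-3-iodophenyl]ethanone
Conditions: NIS (1.0 equiv), MeCN, 0 °C to rt, dark
Reagents that add atoms: N-iodosuccinimide, O=C1CCC(=O)N1I
Why: Electrophilic aromatic iodination of an activated phloroglucinol ring whose two open positions are equivalent by symmetry, so only one monoiodide can form, and the first iodine slows a second substitution.

Step 3
Reactants: 3 1-[4-(benzyloxy)-2,6-dihydroxy-3-iodophenyl]ethanone; 4 4,4,5,5-tetramethyl-2-(1-phenylethenyl)-1,3,2-dioxaborolane
Product: 5 1-[4-(benzyloxy)-2,6-dihydroxy-3-(1-phenylethenyl)phenyl]ethanone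
Conditions: Pd(OAc)2 (5 mol %), SPhos (10 mol %), K3PO4 (4 equiv), 1,4-dioxane/H2O, 80 °C
Reagents that add atoms: none
Why: Suzuki–Miyaura coupling of an aryl iodide with an alkenylboronate, a standard entry to 1,1-diarylethenes; the bulky electron-rich biaryl phosphine is designed for di-ortho-substituted halides, the free phenols are carried as phenoxides, and the acetyl group is inert.

Step 4
Reactants: 5 1-[4-(benzyloxy)-2,6-dihydroxy-3-(1-phenylethenyl)phenyl]ethanone; 6 carbon monoxide
Product: 7 (4R)-8-acetyl-5-(benzyloxy)-7-hydroxy-4-phenyl-3,4-dihydro-2H-chromen-2-one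
Conditions: Pd(OAc)2 (5 mol %), WingPhos (6 mol %, using the enantiomer that gives the 4R lactone), TsOH·H2O (20 mol %), CO (20 bar), 1,2-dichloroethane, 70 °C
Reagents that add atoms: none
Why: Reduction of Pd(OAc)2 under CO to zerovalent palladium and protonation by TsOH should give a cationic diphosphine palladium hydride, which adds across the C=CH2 bond of 5 with H to the diaryl carbon (C4) and Pd to the methylene (C3); CO 6 then inserts into the Pd–C3 bond (C3–C2) and the neighbouring phenol oxygen takes over the acyl group (C2–O1), which frees the hydride again. The closest known reaction type is the palladium-catalysed asymmetric hydroesterification (cyclocarbonylation) of 2-(1-arylvinyl)phenols to 4-aryl-3,4-dihydrocoumarins with P-stereogenic diphosphines, applied here to a more crowded arene. Ring B closes by 6-exo-trig attack of O1 on the acylpalladium carbonyl. C4 is set in the hydropalladation, where the deep chiral pocket of the ligand distinguishes the flat, conjugated phenyl group from ring A, which its two ortho oxygens turn out of the alkene plane, and since the only β-hydrogen of the alkylpalladium is the one just delivered, reversal can only return 5 and no alkene isomer. The linear regiochemistry that is needed follows from the 1,1-disubstitution, because the other mode would require a tertiary dibenzylic palladium alkyl. Of the three ring A oxygens only O1 can close the ring: O5 is benzylated, and the 7-OH lies para to the alkenyl carbon and out of reach, where it also takes the hydrogen bond to the acetyl carbonyl and leaves O1–H free.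

Step 5
Reactants: 7 (4R)-8-acetyl-5-(benzyloxy)-7-hydroxy-4-phenyl-3,4-dihydro-2H-chromen-2-one; 8 3,4-bis(benzyloxy)benzaldehyde
Product: 10 (4R)-5-(benzyloxy)-8-[(2E)-3-[3,4-bis(benzyloxy)phenyl]prop-2-enoyl]-7-hydroxy-4-phenyl-3,4-dihydro-2H-chromen-2-one, via β-hydroxy ketone 9 (not isolated)
Conditions: BF3·OEt2 (2 equiv), 1,4-dioxane, rt; then H2O
Reagents that add atoms: none
Why: Lewis-acid-promoted Claisen–Schmidt condensation, chosen because hydroxide would open the aryl lactone; the BF3-bound ketone enolises and adds to the activated aldehyde, the benzylic aldol 9 loses water under the push of the para-benzyloxy group to give the more stable E-enone, C4 is not involved, and a transiently opened lactone could only reclose on O1 because O5 is blocked.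

Step 6
Reactants: 10 (4R)-5-(benzyloxy)-8-[(2E)-3-[3,4-bis(benzyloxy)phenyl]prop-2-enoyl]-7-hydroxy-4-phenyl-3,4-dihydro-2H-chromen-2-one
Product: 11 (4R)-8-[(2E)-3-(3,4-dihydroxyphenyl)prop-2-enoyl]-5,7-dihydroxy-4-phenyl-3,4-dihydro-2H-chromen-2-one (CNP0187838.1)
Conditions: BCl3 (6 equiv), C6HMe5 (10 equiv), CH2Cl2, −78 °C; then H2O
Reagents that add atoms: none
Why: Lewis-acid debenzylation of aryl benzyl ethers with pentamethylbenzene as a non-basic cation scavenger (Friedel–Crafts capture of the benzyl cation), which at −78 °C should spare the enone that hydrogenolysis would saturate, prevent C-benzylation of ring A, and keep the lactone closed so that it cannot move to the newly freed O5, while C4 stays untouched.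

**Compound list**
1 | 2',4',6'-trihydroxyacetophenone | CC(=O)c1c(O)cc(O)cc1O | starting material
2 | 1-[4-(benzyloxy)-2,6-dihydroxyphenyl]ethanone | CC(=O)c1c(O)cc(OCc2ccccc2)cc1O | intermediate
3 | 1-[4-(benzyloxy)-2,6-dihydroxy-3-iodophenyl]ethanone | CC(=O)c1c(O)cc(OCc2ccccc2)c(I)c1O | intermediate
4 | 4,4,5,5-tetramethyl-2-(1-phenylethenyl)-1,3,2-dioxaborolane | C=C(c1ccccc1)B1OC(C)(C)C(C)(C)O1 | starting material
5 | 1-[4-(benzyloxy)-2,6-dihydroxy-3-(1-phenylethenyl)phenyl]ethanone | CC(=O)c1c(O)cc(OCc2ccccc2)c(C(=C)c2ccccc2)c1O | intermediate
6 | carbon monoxide | [C-]#[O+] | starting material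
7 | (4R)-8-acetyl-5-(benzyloxy)-7-hydroxy-4-phenyl-3,4-dihydro-2H-chromen-2-one | O=C1C[C@H](c2ccccc2)c2c(OCc3ccccc3)cc(O)c(C(C)=O)c2O1 | intermediate
8 | 3,4-bis(benzyloxy)benzaldehyde | O=Cc1ccc(OCc2ccccc2)c(OCc2ccccc2)c1 | starting material
9 | (4R)-5-(benzyloxy)-8-{3-[3,4-bis(benzyloxy)phenyl]-3-hydroxypropanoyl}-7-hydroxy-4-phenyl-3,4-dihydro-2H-chromen-2-one (both carbinol epimers) | O=C1C[C@H](c2ccccc2)c2c(OCc3ccccc3)cc(O)c(C(=O)CC(O)c3ccc(OCc4ccccc4)c(OCc4ccccc4)c3)c2O1 | intermediate
10 | (4R)-5-(benzyloxy)-8-[(2E)-3-[3,4-bis(benzyloxy)phenyl]prop-2-enoyl]-7-hydroxy-4-phenyl-3,4-dihydro-2H-chromen-2-one | O=C1C[C@H](c2ccccc2)c2c(OCc3ccccc3)cc(O)c(C(=O)/C=C/c3ccc(OCc4ccccc4)c(OCc4ccccc4)c3)c2O1 | intermediate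
11 | (4R)-8-[(2E)-3-(3,4-dihydroxyphenyl)prop-2-enoyl]-5,7-dihydroxy-4-phenyl-3,4-dihydro-2H-chromen-2-one | O=C1C[C@H](c2ccccc2)c2c(O)cc(O)c(C(=O)/C=C/c3ccc(O)c(O)c3)c2O1 | target

Total step count: 6. Longest linear sequence: 6 (1 → 2 → 3 → 5 → 7 → 10 → 11).

**Steps most likely to fail**

Risk 1 (step 4):
- What may go wrong: slow hydropalladation of an alkene whose ring A carries two ortho oxygens, weak facial discrimination, or acid-induced oligomerisation of the electron-rich alkene.
- Fallback: ring B is built in racemic form by a known Lewis-acid annulation and then resolved.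
- Setting out from 2, Yb(OTf)3-catalysed reaction with commercial 5-benzylidene Meldrum's acid in MeNO2 at 100 °C is used. This runs through Friedel–Crafts conjugate addition at the free ring carbon, acylation of the only free ortho hydroxyl, and loss of acetone and CO2.
- It should give racemic 8-acetyl-5-(benzyloxy)-7-hydroxy-4-phenyl-3,4-dihydro-2H-chromen-2-one F1.
- Preparative chromatography on a chiral stationary phase then separates this into 7, where the route is rejoined, and (4S)-8-acetyl-5-(benzyloxy)-7-hydroxy-4-phenyl-3,4-dihydro-2H-chromen-2-one F2.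

Risk 2 (step 5):
- What may go wrong: sluggish enolisation of the flanked ketone, hydrolytic opening of the lactone by the water of condensation, or oxa-Michael closure of the 7-OH onto the new enone.
- Fallback: the enol component is preformed and the aldol and the dehydration are run separately.
- Setting out from 7, TMSOTf/Et3N in CH2Cl2 at 0 °C should give (4R)-5-(benzyloxy)-4-phenyl-7-[(trimethylsilyl)oxy]-8-{1-[(trimethylsilyl)oxy]ethenyl}-3,4-dihydro-2H-chromen-2-one F3.
- A Mukaiyama aldol addition of F3 to 8 with BF3·OEt2 at −78 °C and a mildly acidic work-up should give the β-hydroxy ketone 9, isolated in this variant.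
- Catalytic TsOH in toluene at or slightly above room temperature dehydrates 9 to 10, where the route is rejoined.

Risk 3 (step 3):
- What may go wrong: loss of iodine by protodehalogenation, slow transmetalation at a carbon flanked by two oxygens, or protodeboronation of the alkenylboronate.
- Fallback: the halide and the boronate are both dropped and the C–C bond is made by electrophilic substitution.
- Setting out from 2, metal-triflate-catalysed Friedel–Crafts alkenylation with phenylacetylene (In(OTf)3, 10 mol %, 1,2-dichloroethane, 80 °C) is used. It adds the arene in the Markovnikov sense to the alkyne.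
- Because the two free ring positions of 2 are equivalent, this should lead directly to 5, where the route is rejoined. It bypasses 3 and 4 and makes no compound outside the list (entry F0).

Further compounds
F1 | step 4 | racemic 8-acetyl-5-(benzyloxy)-7-hydroxy-4-phenyl-3,4-dihydro-2H-chromen-2-one | O=C1CC(c2ccccc2)c2c(OCc3ccccc3)cc(O)c(C(C)=O)c2O1
F2 | step 4 | (4S)-8-acetyl-5-(benzyloxy)-7-hydroxy-4-phenyl-3,4-dihydro-2H-chromen-2-one | O=C1C[C@@H](c2ccccc2)c2c(OCc3ccccc3)cc(O)c(C(C)=O)c2O1
F3 | step 5 | (4R)-5-(benzyloxy)-4-phenyl-7-[(trimethylsilyl)oxy]-8-{1-[(trimethylsilyl)oxy]ethenyl}-3,4-dihydro-2H-chromen-2-one | O=C1C[C@H](c2ccccc2)c2c(OCc3ccccc3)cc(O[Si](C)(C)C)c(C(=C)O[Si](C)(C)C)c2O1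
F0 | step 3 | none | none
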